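The earlier runs and the new flask come from a simulation for substances that don't exist; the scatter is artificial.

- The closed, stirred vessel of flask eta, the flask asked about, holds solid substrate and partner at 25 °C, and its target reading stands at 8.3 % at 50.0 min and 8.3 % at 60.0 min.

| setting | eta | theta | flask |
|---|---|---|---|
| solid substrate | 0.25 M | 0.50 M | 0.25 M |
| partner | 0.80 equiv | 0.80 equiv | 0.800 equiv |
| temperature | 25 °C | 10 °C | 25 °C |
| remark | the very flask that is asked about, followed so far | run made earlier |  |
| time |  |  | 1.0 h |

| eta: time / min | eta: target / % | theta: time / min | theta: target / % |
|---|---|---|---|
| 15.0 | 5.4 | 0.833 | 0 |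
| 30.0 | 7.6 | 2.00 | 0.1 |
| 50.0 | 8.3 | 4.00 | 0.7 |
| 60.0 | 8.3 | 10.0 | 1.8 |

(each reading ± 1 percentage point)

- green: change nothing and wait 30 min more
- red: at 1.0 h add partner, 100 % of the amount charged, then wait 30 min
- violet: at 1.0 h take out 90 % of the target then present, then wait 30 min
- amber: at 1.0 h raise the temperature by 25 K, then wait 30 min

- as a solid, counted per litre of solution: solid substrate
- what is taken out of target is counted as made
- at the start none of the solid substrate is in solution
- additions bring no volume worth counting

- target, in percent of the solid substrate first charged, at 1.0 h
- which option adds most target ("none" when 2 percentage points or less is all one gets) (green / red / violet / amber / none)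
- target present, with what was taken out counted in, in percent of the solid substrate first charged, after violet
- target present, with what was taken out counted in, in percent of the solid substrate first charged, after amber

- This reckoning freezes one quantity, the partner yield 0.104, the plateau reading of target in flask eta divided by the equivalents of partner charged.
- It reads the plateau as the end of a charge: partner is taken as the limiting reagent, and the part of it not found as target is taken to go by paths that make none.
- Time: the last two readings differ by 0 percentage points, inside the scatter of 1 point, so by hand green adds nothing.
- Partner: red brings a fresh dose of 100 % of the charge, so by hand the partner yield adds 8.3 points.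
- Removal: taking out 90 % of the target brings no fresh partner, so by hand violet, with what was taken out counted in, stays near 8.3 %.
- Temperature: a rise of 25 K brings no new partner, so by hand amber also stays near 8.3 %.
- The forecast gives 8.3 % (range 7.5 % to 9.2 %) for now, chooses red, and puts violet at 14.4 % and amber at 9 %, on the grounds of “a reversible reaction fed by a saturated solution”.
- The two part at violet, where the forecast stands higher than this reckoning.
- Flask eta gives 9.08 % at 1.0 h, 9.12 % after violet and 9.11 % after amber.

    starting material + partner → target (k = 0.00910 /M/s, Ea = 74.0 kJ/mol)
    starting material + 2 partner → side product (k = 0.0310 /M²/s, Ea = 55.0 kJ/mol)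
    solid substrate ⇌ starting material, rate k3*(cs3 - [starting material]) while solid is left; crystals form when [starting material] > cs3 (solubility = 28.0 mM, k = 0.00640 /s)
    partner → decomposed reagent (k = 0.00130 /s, Ea = 91.0 kJ/mol)
    (constants at 25 °C)

- In flask eta, red adds 9.9 points, more than green at 0.042 points, violet at 0.042 points or amber at 0.029 points, and the free partner at 60.0 min is 0.345 % of its charge. The partner yield puts flask eta after red at 16.6 %, and the flask stands at 19.0 %. For the neighbour charged with 2.00 equiv of partner, the partner yield gives 20.8 %, and that flask holds 17.4 % of target beside 11.3 % of side product.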